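We choose to follow the rate of target and ask what brings it to a stop.

| flask | substrate | first nucleophile | solid second nucleophile | remark | time |
|---|---|---|---|---|---|
| west | 0.050 M | 0.70 equiv | 0.50 equiv | run made earlier |  |
| north-west | 0.050 M | 1.1 equiv | 0.50 equiv | run made earlier |  |
| flask | 0.050 M | 0.500 equiv | 0.500 equiv |  | 2.0 min |

| run | time / s | target / % | other capture product / % |
|---|---|---|---|
| west | 15.0 | 36 | 8 |
| west | 30.0 | 41 | 17 |
| west | 40.0 | 45 | 21 |
| west | 60.0 | 43 | 21 |
| west | 80.0 | 42 | 23 |
| west | 90.0 | 47 | 21 |
| north-west | 10.0 | 34 | 4 |
| north-west | 12.0 | 39 | 4 |
| north-west | 20.0 | 49 | 10 |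
| north-west | 25.0 | 48 | 10 |
| north-west | 40.0 | 51 | 9 |
| north-west | 60.0 | 52 | 13 |
| north-west | 90.0 | 58 | 12 |

(readings scatter by 1.5 percentage points)

- the numbers in the tables scatter by 1.5 percentage points (one standard deviation)
- at the start none of the solid second nucleophile is in solution

- share of target in target plus other capture product at 0.40 s
- share of target in target plus other capture product at 2.0 min

At the start the other capture product has no rate, since none of the solid second nucleophile is in solution. So at 0.40 s, far before the earliest reading of either run, we expect a target share near the top.

The end needs more. In the west run target reads 36% at 15.0 s, then from 40.0 s on it scatters around a level. We assume that first nucleophile, charged below the substrate and so the limiting reagent for target in the west run, has by then reacted. The keep f, a reading with the scatter of those numbers, is 0.632, the level of target per equivalent of first nucleophile charged. Likewise g is 0.717, the west level of other capture product per part of substrate beyond that charge.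

Our flask has the substrate and solid charges of the west run, so we carry f and g over as an assumption. This gives target 31.6% and other capture product 35.8%, so a share of 46.9% at 2.0 min.

The forecast says 99% (96% to 100%) at 0.40 s, and 56% (49% to 63%) at 2.0 min, the latter from a ratio "roughly linear in 1/equiv". Our end share is lower than that.

The flask gives a target share of 99.3% at 0.40 s and 48.7% at 2.0 min.

    substrate + intermediate → side product (k = 0.350 M⁻¹ s⁻¹)
    first nucleophile + intermediate → target (k = 11000 M⁻¹ s⁻¹)
    second nucleophile + intermediate → other capture product (k = 3600 M⁻¹ s⁻¹)
    intermediate → solvolysis product (k = 18.0 s⁻¹)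
    substrate → intermediate (k = 0.0720 s⁻¹)
    target ⇌ isomer of the product (K = 0.520, k = 0.130 s⁻¹)
    solid second nucleophile ⇌ second nucleophile, rate k7*(cs7 - [second nucleophile]) while solid is left; crystals form when [second nucleophile] > cs7 (solubility = 21.0 mM, k = 0.120 s⁻¹)

By their own step alone, both ways together, target and the isomer of the product relax with a half-life of 1.82 s, short against the run, and at 2.00 min the flask holds 32.6% target beside 17.0% isomer, against our 31.6% from f.

On the neighbour flask charged with 0.120 equiv of first nucleophile, f gives 7.59% target. At 2.00 min that neighbour flask holds 7.89% target.

The readings come from a simulation for substances that don't exist.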